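Numbering of the target: oxolane O1, C2 (4-hydroxyphenyl), C3 (bears ketone carbon C6), C4 (bears carbinol carbon C7), C5 (2,4-dihydroxyphenyl).
Retrosynthesis first cuts the C6–aryl bond (aryl ketone and C7–OH from a γ-lactone plus an aryllithium), then C2–C3 and C4–C5 of the oxolane together.
Enabling feature: C2–O1–C5 is a 1,3-diaryl carbonyl ylide, and C3/C4 with their cis carbon substituents C6 and C7 are the α,β-carbons, the carbonyl and the γ-carbon of a 5-aryl butenolide (lactone ring C6–C3–C4–C7–O).
Forward: silylated 4-hydroxybenzaldehyde gives the (R)-butenolide (alkynylation, semihydrogenation, lactonisation) and, via a styrene, Heck coupling and epoxidation, a trans-diaryloxirane; photolysis of the oxirane with the butenolide closes the oxolane ring, the only ring of the target, onto the temporary lactone; acetate-to-silyl exchange, aryllithium opening of the lactone and desilylation finish the route.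
Stereochemistry: C7 from the catalytic asymmetric alkynylation; C3 and C4 from cis addition to the butenolide face anti to the C7 aryl; C2 and C5 from the sickle-shaped ylide formed by disrotatory opening of the trans-oxirane, with the lactone ring endo.

Key step: step 8

Remarks on the chemistry
- Oxirane 12 is used as the racemate, because both of its stereocentres vanish in the planar ylide.
- In step 2 the ProPhenol antipode is the one whose dinuclear zinc complex adds the acetylide to the Re face of the aldehyde; the sense would be checked on the first batch of 5, and the other antipode is equally available.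
- Compound 20 may exist partly as its ring-closed hemiketal; both forms give 21, and it is named as the open hydroxy ketone.
- The acetates on the resorcinol ring of the dipole are chosen because they make C5 the carbanion-like ylide terminus, do not absorb near 300 nm and come off under very mild base; silyl ethers replace benzyl ethers because aryl benzyl ethers are photolabile.

Step 1
Reactants: 1 4-hydroxybenzaldehyde
Product: 2 4-[(triisopropylsilyl)oxy]benzaldehyde
Conditions: TIPSCl, imidazole, DMF, rt
Reagents that add atoms: chlorotriisopropylsilane (TIPSCl), CC(C)[Si](Cl)(C(C)C)C(C)C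
Why: Imidazole-mediated O-silylation of a phenol is routine, and the TIPS ether has no photolabile C–O bond, resists mild base and aryllithium, and is removed by fluoride at the end.

Step 2
Reactants: 2 4-[(triisopropylsilyl)oxy]benzaldehyde; 3 methyl propiolate
Product: 5 methyl (S)-4-hydroxy-4-{4-[(triisopropylsilyl)oxy]phenyl}but-2-ynoate, via alkynylzinc 4 (not isolated)
Conditions: Me2Zn, ProPhenol (10 mol%, Re-face antipode), Ph3PO (20 mol%), PhMe, 4 °C; aqueous work-up
Reagents that add atoms: none
Why: Dinuclear zinc–ProPhenol catalysed asymmetric alkynylation, in which the methylzinc acetylide 4 adds to the zinc-bound aldehyde inside the chiral pocket; Re-face delivery sets the future C7 as the S carbinol.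

Step 3
Reactants: 5 methyl (S)-4-hydroxy-4-{4-[(triisopropylsilyl)oxy]phenyl}but-2-ynoate
Product: 7 (R)-5-{4-[(triisopropylsilyl)oxy]phenyl}furan-2(5H)-one, via Z-hydroxy enoate 6 (not isolated)
Conditions: H2 (1 atm), Pd/CaCO3 poisoned with Pb(OAc)2, quinoline, EtOAc, rt; then pyridinium p-toluenesulfonate (cat.), CH2Cl2, rt
Reagents that add atoms: none
Why: Lindlar semihydrogenation adds hydrogen syn and stops at the Z-enoate 6, whose cis hydroxyl and ester lactonise under mild acid; the stereocentre is untouched (S becomes R only through the priority rules), and base is avoided because γ-aryl butenolides racemise through their furanolate.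

Step 4
Reactants: 2 4-[(triisopropylsilyl)oxy]benzaldehyde
Product: 8 triisopropyl(4-vinylphenoxy)silane
Conditions: Ph3PCH3Br, KOt-Bu, THF, 0 °C to rt
Reagents that add atoms: methyltriphenylphosphonium bromide, C[P+](c1ccccc1)(c1ccccc1)c1ccccc1.[Br-]
Why: Wittig methylenation of an aryl aldehyde with the non-stabilised ylide is reliable and leaves the aryl silyl ether intact.

Step 5
Reactants: 9 4-bromoresorcinol
Product: 10 4-bromo-1,3-phenylene diacetate
Conditions: Ac2O, pyridine, DMAP (cat.), CH2Cl2, 0 °C to rt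
Reagents that add atoms: acetic anhydride, CC(=O)OC(C)=O
Why: DMAP-catalysed O-acetylation of both phenols is routine, and the acetates make this ring the electron-poor partner of the later ylide.

Step 6
Reactants: 8 triisopropyl(4-vinylphenoxy)silane; 10 4-bromo-1,3-phenylene diacetate
Product: 11 4-[(E)-2-{4-[(triisopropylsilyl)oxy]phenyl}ethenyl]-1,3-phenylene diacetate
Conditions: Pd2(dba)3 (1.5 mol%), [(t-Bu)3PH]BF4 (6 mol%), Cy2NMe, 1,4-dioxane, 40 °C
Reagents that add atoms: none
Why: Mizoroki–Heck reaction (oxidative addition of the aryl bromide to zerovalent palladium, syn insertion at the unsubstituted styrene terminus, syn β-hydride elimination) gives the E-stilbene, and the hindered amine base leaves the aryl acetates alone.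

Step 7
Reactants: 11 4-[(E)-2-{4-[(triisopropylsilyl)oxy]phenyl}ethenyl]-1,3-phenylene diacetate
Product: 12 rac-4-[(2R,3R)-3-{4-[(triisopropylsilyl)oxy]phenyl}oxiran-2-yl]-1,3-phenylene diacetate (trans-oxirane, racemate)
Conditions: dimethyldioxirane (acetone solution), CH2Cl2, 0 °C; evaporate
Reagents that add atoms: dimethyldioxirane, CC1(C)OO1
Why: Dioxirane epoxidation transfers oxygen in a concerted, stereospecific syn fashion, so the E-alkene can only give the trans-oxirane; the neutral medium and volatile by-product spare the acid-sensitive electron-rich oxirane from chromatography.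

Step 8
Reactants: 12 rac-trans-oxirane; 7 (R)-5-{4-[(triisopropylsilyl)oxy]phenyl}furan-2(5H)-one
Product: 14 4-{(3R,3aS,4R,6R,6aR)-1-oxo-3,6-bis{4-[(triisopropylsilyl)oxy]phenyl}tetrahydro-1H,3H-furo[3,4-c]furan-4-yl}-1,3-phenylene diacetate (cis-fused; target C2 and C7 aryl groups on the convex face, C5 aryl on the concave face), via carbonyl ylide 13 (not isolated)
Conditions: hν (300 nm lamps, quartz), degassed MeCN, 10 °C; 7 (0.15 M), 12 (2.5 equiv, in portions), stopped at partial conversion
Reagents that add atoms: none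
Why: Excitation of the 4-silyloxyphenyl chromophore of 12 should cleave the oxirane C–C bond in a disrotatory sense, so the trans-oxirane (either enantiomer) opens to the planar sickle-shaped (exo,endo) ylide 13, which adds as the 4π component across the electron-poor C3=C4 bond of 7 in a concerted suprafacial [3+2] cycloaddition; the closest known reaction type is the photolysis of 2,3-diaryloxiranes with trapping of the carbonyl ylide by acrylates, fumarates and maleic derivatives. The oxolane ring closes in this one intermolecular event, C2–C3 and C4–C5 forming together through a five-membered envelope transition state. C3 and C4 come out cis because the Z-alkene is locked in the lactone ring, and their absolute configuration follows from attack on the butenolide face anti to the C7 aryl group. C2 and C5 come out trans because the sickle geometry is transferred: the ortho-substituted diacetoxyphenyl group should take the outward ylide position and the lactone should sit under O1, away from the inward-turned silyloxyphenyl group, which places the C5 aryl cis and the C2 aryl trans to the lactone. The step needs C5 to bond to C4, which the push–pull polarisation should secure (acetoxy-deactivated aryl on the carbanion-like C5 that attacks the β-carbon, donor aryl on the oxocarbenium-like C2), and it needs light near 300 nm so that the aryl acetate ring is not excited into photo-Fries chemistry.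

Step 9
Reactants: 14 furofuranone diacetate
Product: 16 (3R,3aS,4R,6R,6aR)-4-{2,4-bis[(tert-butyldimethylsilyl)oxy]phenyl}-3,6-bis{4-[(triisopropylsilyl)oxy]phenyl}tetrahydro-1H,3H-furo[3,4-c]furan-1-one, via diphenol 15 (not isolated)
Conditions: K2CO3 (0.3 equiv), MeOH–THF, 0 °C; pH 7 buffer, extract, concentrate; then TBSCl, imidazole, DMF, 0 °C to rt
Reagents that add atoms: tert-butylchlorodimethylsilane (TBSCl), CC(C)(C)[Si](C)(C)Cl
Why: Base-catalysed methanolysis cleaves aryl acetates within minutes at 0 °C while the hindered aryl TIPS ethers and the cis-fused γ-lactone persist, and the air-sensitive diphenol 15 is silylated at once; the C7 aryl keeps its silyl ether, so no para-phenoxide can expel the lactone carboxylate as a quinone methide.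

Step 10
Reactants: 9 4-bromoresorcinol
Product: 17 [(4-bromo-1,3-phenylene)bis(oxy)]bis(triisopropylsilane)
Conditions: TIPSCl, imidazole, DMF, rt to 40 °C
Reagents that add atoms: chlorotriisopropylsilane (TIPSCl), CC(C)[Si](Cl)(C(C)C)C(C)C
Why: Routine bis-silylation of the phenols; the bulky TIPS group is chosen to suppress 1,3 O-to-C silyl migration in the ortho-lithiated ether of the next step.

Step 11
Reactants: 17 [(4-bromo-1,3-phenylene)bis(oxy)]bis(triisopropylsilane); 16 bis-TBS furofuranone
Product: 20 {2,4-bis[(triisopropylsilyl)oxy]phenyl}[(2R,3R,4R,5R)-5-{2,4-bis[(tert-butyldimethylsilyl)oxy]phenyl}-4-[(R)-hydroxy{4-[(triisopropylsilyl)oxy]phenyl}methyl]-2-{4-[(triisopropylsilyl)oxy]phenyl}oxolan-3-yl]methanone, via aryllithium 18 (not isolated), via lithium hemiketal alkoxide 19 (not isolated)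
Conditions: 17 (1.5 equiv), n-BuLi (1.4 equiv), THF, −78 °C; then 16, −78 °C; AcOH, −78 °C to rt
Reagents that add atoms: none
Why: Bromine–lithium exchange gives aryllithium 18, which adds once to the lactone carbonyl (acyl substitution of a lactone by an organolithium); the tetrahedral alkoxide 19 persists at −78 °C and blocks a second addition, and cold protonation releases the C6 aryl ketone and the C7 hydroxyl without touching a stereocentre.

Step 12
Reactants: 20 hexasilylated hydroxy ketone
Product: 21 (2,4-dihydroxyphenyl){(2R,3R,4R,5R)-5-(2,4-dihydroxyphenyl)-4-[(R)-hydroxy(4-hydroxyphenyl)methyl]-2-(4-hydroxyphenyl)oxolan-3-yl}methanone (CNP0244141.1)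
Conditions: Bu4NF, AcOH (1:1, excess), THF, 0 °C
Reagents that add atoms: none
Why: Fluoride-mediated desilylation removes all six aryl silyl ethers readily, and the acetic acid buffer keeps the phenoxides protonated so that retro-oxa-Michael opening of the β-alkoxy ketone, C3 epimerisation and quinone-methide formation at C2, C5 or C7 should not be triggered.

Compound list
1 | 4-hydroxybenzaldehyde | O=Cc1ccc(O)cc1 | starting material
2 | 4-[(triisopropylsilyl)oxy]benzaldehyde | O=Cc1ccc(O[Si](C(C)C)(C(C)C)C(C)C)cc1 | intermediate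
3 | methyl propiolate | C#CC(=O)OC | starting material
4 | methyl 3-(methylzincio)prop-2-ynoate | C[Zn]C#CC(=O)OC | intermediate (not isolated)
5 | methyl (S)-4-hydroxy-4-{4-[(triisopropylsilyl)oxy]phenyl}but-2-ynoate | COC(=O)C#C[C@@H](O)c1ccc(O[Si](C(C)C)(C(C)C)C(C)C)cc1 | intermediate
6 | methyl (R,Z)-4-hydroxy-4-{4-[(triisopropylsilyl)oxy]phenyl}but-2-enoate | COC(=O)/C=C\[C@@H](O)c1ccc(O[Si](C(C)C)(C(C)C)C(C)C)cc1 | intermediate (not isolated)
7 | (R)-5-{4-[(triisopropylsilyl)oxy]phenyl}furan-2(5H)-one | O=C1C=C[C@@H](O1)c1ccc(O[Si](C(C)C)(C(C)C)C(C)C)cc1 | intermediate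
8 | triisopropyl(4-vinylphenoxy)silane | C=Cc1ccc(O[Si](C(C)C)(C(C)C)C(C)C)cc1 | intermediate
9 | 4-bromoresorcinol | Oc1ccc(Br)c(O)c1 | starting material
10 | 4-bromo-1,3-phenylene diacetate | CC(=O)Oc1ccc(Br)c(OC(C)=O)c1 | intermediate
11 | 4-[(E)-2-{4-[(triisopropylsilyl)oxy]phenyl}ethenyl]-1,3-phenylene diacetate | CC(=O)Oc1ccc(/C=C/c2ccc(O[Si](C(C)C)(C(C)C)C(C)C)cc2)c(OC(C)=O)c1 | intermediate
12 | rac-4-[(2R,3R)-3-{4-[(triisopropylsilyl)oxy]phenyl}oxiran-2-yl]-1,3-phenylene diacetate (trans; racemate, one enantiomer drawn) | CC(=O)Oc1ccc([C@@H]2O[C@H]2c2ccc(O[Si](C(C)C)(C(C)C)C(C)C)cc2)c(OC(C)=O)c1 | intermediate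
13 | sickle-shaped (exo,endo) carbonyl ylide from 12: diacetoxyphenyl-CH(–)–O(+)=CH-(4-silyloxyphenyl), diacetoxyphenyl outward | CC(=O)Oc1ccc([CH-][O+]=Cc2ccc(O[Si](C(C)C)(C(C)C)C(C)C)cc2)c(OC(C)=O)c1 | intermediate (not isolated)
14 | 4-{(3R,3aS,4R,6R,6aR)-1-oxo-3,6-bis{4-[(triisopropylsilyl)oxy]phenyl}tetrahydro-1H,3H-furo[3,4-c]furan-4-yl}-1,3-phenylene diacetate | O=C3[C@@H]1[C@H]([C@@H](O3)c4ccc(O[Si](C(C)C)(C(C)C)C(C)C)cc4)[C@H](c4ccc(OC(C)=O)cc4OC(C)=O)O[C@H]1c1ccc(O[Si](C(C)C)(C(C)C)C(C)C)cc1 | intermediate
15 | (3R,3aS,4R,6R,6aR)-4-(2,4-dihydroxyphenyl)-3,6-bis{4-[(triisopropylsilyl)oxy]phenyl}tetrahydro-1H,3H-furo[3,4-c]furan-1-one | O=C3[C@@H]1[C@H]([C@@H](O3)c4ccc(O[Si](C(C)C)(C(C)C)C(C)C)cc4)[C@H](c4ccc(O)cc4O)O[C@H]1c1ccc(O[Si](C(C)C)(C(C)C)C(C)C)cc1 | intermediate (not isolated)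
16 | (3R,3aS,4R,6R,6aR)-4-{2,4-bis[(tert-butyldimethylsilyl)oxy]phenyl}-3,6-bis{4-[(triisopropylsilyl)oxy]phenyl}tetrahydro-1H,3H-furo[3,4-c]furan-1-one | O=C3[C@@H]1[C@H]([C@@H](O3)c4ccc(O[Si](C(C)C)(C(C)C)C(C)C)cc4)[C@H](c4ccc(O[Si](C)(C)C(C)(C)C)cc4O[Si](C)(C)C(C)(C)C)O[C@H]1c1ccc(O[Si](C(C)C)(C(C)C)C(C)C)cc1 | intermediate
17 | [(4-bromo-1,3-phenylene)bis(oxy)]bis(triisopropylsilane) | Brc1ccc(O[Si](C(C)C)(C(C)C)C(C)C)cc1O[Si](C(C)C)(C(C)C)C(C)C | intermediate
18 | {2,4-bis[(triisopropylsilyl)oxy]phenyl}lithium | [Li]c1ccc(O[Si](C(C)C)(C(C)C)C(C)C)cc1O[Si](C(C)C)(C(C)C)C(C)C | intermediate (not isolated)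
19 | lithium hemiketal alkoxide from addition of 18 to the lactone carbonyl of 16 (anomeric centre undefined, other centres as in 16) | [Li]OC3(c5ccc(O[Si](C(C)C)(C(C)C)C(C)C)cc5O[Si](C(C)C)(C(C)C)C(C)C)[C@@H]1[C@H]([C@@H](O3)c4ccc(O[Si](C(C)C)(C(C)C)C(C)C)cc4)[C@H](c4ccc(O[Si](C)(C)C(C)(C)C)cc4O[Si](C)(C)C(C)(C)C)O[C@H]1c1ccc(O[Si](C(C)C)(C(C)C)C(C)C)cc1 | intermediate (not isolated)
20 | {2,4-bis[(triisopropylsilyl)oxy]phenyl}[(2R,3R,4R,5R)-5-{2,4-bis[(tert-butyldimethylsilyl)oxy]phenyl}-4-[(R)-hydroxy{4-[(triisopropylsilyl)oxy]phenyl}methyl]-2-{4-[(triisopropylsilyl)oxy]phenyl}oxolan-3-yl]methanone | O=C(c1ccc(O[Si](C(C)C)(C(C)C)C(C)C)cc1O[Si](C(C)C)(C(C)C)C(C)C)[C@@H]1[C@H]([C@@H](O)c2ccc(O[Si](C(C)C)(C(C)C)C(C)C)cc2)[C@H](c2ccc(O[Si](C)(C)C(C)(C)C)cc2O[Si](C)(C)C(C)(C)C)O[C@H]1c1ccc(O[Si](C(C)C)(C(C)C)C(C)C)cc1 | intermediate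
21 | (2,4-dihydroxyphenyl){(2R,3R,4R,5R)-5-(2,4-dihydroxyphenyl)-4-[(R)-hydroxy(4-hydroxyphenyl)methyl]-2-(4-hydroxyphenyl)oxolan-3-yl}methanone | O=C(c1ccc(O)cc1O)[C@@H]1[C@H]([C@@H](O)c2ccc(O)cc2)[C@H](c2ccc(O)cc2O)O[C@H]1c1ccc(O)cc1 | target

Total step count: 12. Longest linear sequence: 8 steps (steps 1, 4, 6, 7, 8, 9, 11, 12) from 4-hydroxybenzaldehyde.

Steps most likely to fail

Step 8. The step may fail in several ways:
- The ylide may relax from the sickle to the exo,exo form, or reclose to the cis-oxirane, before it is trapped.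
- The wrong aryl group may turn inward, or the lactone may approach exo, which scrambles C2 and C5.
- Regiocontrol may leak against the steric preference.
- The butenolide or the adduct may itself be excited and degrade.

The fallback sets out from 12 and 7 and generates the ylide by electron transfer instead. The two are irradiated at 420 nm in MeCN with catalytic 9,10-dicyanoanthracene, where only the sensitiser absorbs. Oxidation of the silyloxyaryl oxirane, C–C cleavage of the radical cation and back electron transfer are expected to give the relaxed exo,exo ylide. Its endo addition anti to the C7 aryl should give the all-cis 2,5-diaryl adduct 2-epi-14 F1 (target numbering). Catalytic BF3·OEt2 in CH2Cl2 at −40 °C should then ionise reversibly only the benzylic C2–O1 bond next to the donor aryl, since C5 next to the diacetoxyphenyl ring cannot support a cation. The crowded concave silyloxyphenyl group would thereby move to the convex face, and the route is rejoined at 14.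

Step 11. The hindered aryllithium may deprotonate the lactone at C3 instead of adding, may undergo O-to-C silyl migration if it warms, or may add twice once the hemiketal alkoxide collapses. The fallback sets out from 16 and makes the ketone through an N-methoxy-N-methylamide. MeNH(OMe)·HCl and i-PrMgCl in THF at −20 °C should open the lactone to the γ-hydroxy N-methoxy-N-methylamide F2. Et3SiCl and imidazole in CH2Cl2 cap the C7 hydroxyl to give the triethylsilyl ether F3. Aryllithium 18 (from 17 as in step 11) at −78 °C adds once through the chelated tetrahedral intermediate to give the C7-O-triethylsilyl ketone F4. The conditions of step 12 then remove all seven silyl groups, so the route is rejoined at 21.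

Step 2. The electron-rich aldehyde may react sluggishly and with incomplete facial control, and any shortfall in enantiopurity is carried through every later intermediate. The fallback sets out from 2. Vinylmagnesium bromide in THF at 0 °C gives the racemic allylic alcohol 1-{4-[(triisopropylsilyl)oxy]phenyl}prop-2-en-1-ol F5. Immobilised Candida antarctica lipase B with vinyl acrylate in tert-butyl methyl ether is expected to acylate only the R enantiomer (aryl as the large group of the empirical lipase rule), giving (R)-1-{4-[(triisopropylsilyl)oxy]phenyl}prop-2-en-1-yl acrylate F6, which is separated from the unreacted S alcohol. Ring-closing metathesis with the second-generation Grubbs catalyst RuCl2(=CHPh)(H2IMes)(PCy3) in CH2Cl2 at 40 °C then closes the butenolide, and the route is rejoined at 7.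

Further compounds
F1 | step 8 | 4-{(3R,3aS,4R,6S,6aR)-1-oxo-3,6-bis{4-[(triisopropylsilyl)oxy]phenyl}tetrahydro-1H,3H-furo[3,4-c]furan-4-yl}-1,3-phenylene diacetate (2-epi-14, all-cis 2,5-diaryl adduct) | O=C3[C@@H]1[C@H]([C@@H](O3)c4ccc(O[Si](C(C)C)(C(C)C)C(C)C)cc4)[C@H](c4ccc(OC(C)=O)cc4OC(C)=O)O[C@@H]1c1ccc(O[Si](C(C)C)(C(C)C)C(C)C)cc1
F2 | step 11 | (2R,3R,4R,5R)-5-{2,4-bis[(tert-butyldimethylsilyl)oxy]phenyl}-4-[(R)-hydroxy{4-[(triisopropylsilyl)oxy]phenyl}methyl]-N-methoxy-N-methyl-2-{4-[(triisopropylsilyl)oxy]phenyl}oxolane-3-carboxamide | CON(C)C(=O)[C@@H]1[C@H]([C@@H](O)c2ccc(O[Si](C(C)C)(C(C)C)C(C)C)cc2)[C@H](c2ccc(O[Si](C)(C)C(C)(C)C)cc2O[Si](C)(C)C(C)(C)C)O[C@H]1c1ccc(O[Si](C(C)C)(C(C)C)C(C)C)cc1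
F3 | step 11 | triethylsilyl ether of F2 at the C7 hydroxyl (configuration as in F2) | CON(C)C(=O)[C@@H]1[C@H]([C@@H](O[Si](CC)(CC)CC)c2ccc(O[Si](C(C)C)(C(C)C)C(C)C)cc2)[C@H](c2ccc(O[Si](C)(C)C(C)(C)C)cc2O[Si](C)(C)C(C)(C)C)O[C@H]1c1ccc(O[Si](C(C)C)(C(C)C)C(C)C)cc1
F4 | step 11 | C7-O-triethylsilyl ether of ketone 20 (configuration as in 20) | O=C(c1ccc(O[Si](C(C)C)(C(C)C)C(C)C)cc1O[Si](C(C)C)(C(C)C)C(C)C)[C@@H]1[C@H]([C@@H](O[Si](CC)(CC)CC)c2ccc(O[Si](C(C)C)(C(C)C)C(C)C)cc2)[C@H](c2ccc(O[Si](C)(C)C(C)(C)C)cc2O[Si](C)(C)C(C)(C)C)O[C@H]1c1ccc(O[Si](C(C)C)(C(C)C)C(C)C)cc1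
F5 | step 2 | rac-1-{4-[(triisopropylsilyl)oxy]phenyl}prop-2-en-1-ol | C=CC(O)c1ccc(O[Si](C(C)C)(C(C)C)C(C)C)cc1
F6 | step 2 | (R)-1-{4-[(triisopropylsilyl)oxy]phenyl}prop-2-en-1-yl acrylate | C=C[C@@H](OC(=O)C=C)c1ccc(O[Si](C(C)C)(C(C)C)C(C)C)cc1
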